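A small charge of free catalyst, 0.50 mM, works through a racemate while its partner arrives by dissolving, so the question is how far that charge pulls the partner down.

left-handed substrate 0.050 M; solid reagent 0.0500 M; free catalyst 0.50 mM; right-handed substrate 0.050 M
    free catalyst + left-handed substrate ⇌ catalyst intermediate A (K1 = 8.2 M⁻¹, k1 = 498 M⁻¹ s⁻¹)
    free catalyst + right-handed substrate ⇌ catalyst intermediate B (K2 = 31 M⁻¹, k2 = 733 M⁻¹ s⁻¹)
    partner + catalyst intermediate A → free catalyst + left-handed product (k3 = 433 M⁻¹ s⁻¹)
    partner + catalyst intermediate B → free catalyst + right-handed product (k4 = 148 M⁻¹ s⁻¹)
    left-handed substrate ⇌ right-handed substrate (k5 = 0.0355 s⁻¹)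
    solid reagent ⇌ partner, rate k6*(cs6 - [partner]) while solid is left; crystals form when [partner] > cs6 (cs6 = 6.6 mM, k6 = 0.0179 s⁻¹)
- apparent order in free catalyst when 30% of the left-handed substrate and right-handed substrate together are converted (percent change of the rate of making left-handed product for one percent more free catalyst charged)
- free catalyst is single-handed; left-handed substrate and right-handed substrate are mirror images of each other, charged as a racemate, each of them at the stated concentration
- as a solid, counted per litre of solution: solid reagent
- at the start none of the solid reagent is in solution
- charge of left-handed substrate (flask): 0.050 M

Here is my own reckoning at the asked conversion. Suppose first that the two substrates stay equal, so each stands at 0.0350 M. The slower release of bound substrate, 23.6 s⁻¹ from catalyst intermediate B, beats the quicker turnover, 2.86 s⁻¹ of catalyst intermediate A even with [partner] at 6.6 mM, so binding stays at equilibrium. Free catalyst, catalyst intermediate A and catalyst intermediate B then stand as one to 0.287 to 1.08, which sum to 2.37.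

The two intermediates consume partner with a pseudo-first-order coefficient, the drain, of 0.0600 s⁻¹, above the dissolution coefficient 0.0179 s⁻¹. Setting dissolution equal to drain gives [partner] as 6.6 mM times the dissolution share, the dissolution coefficient divided by itself plus the drain: 0.230. That puts [partner] at 1.52 mM. One percent more catalyst raises [catalyst intermediate A] by one percent and lowers [partner] by one percent times one minus the share, so the order equals the share.

This balance relaxes with a time constant of 12.8 s, against roughly 330 s to reach the conversion, and I reckon 37.0% of the solid reagent remains by then.

The weak link is the equality of the substrates. Right-handed product forms 1.29 times as fast as left-handed, but that rate difference over twice 0.0355 s⁻¹ leaves a gap of 0.163 mM, or 0.466% of either substrate. I commit to the share.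

The forecast also gives 0.23, holding that “the reaction is mostly dissolution-limited”.

The simulation gives 0.23, and the flask reaches that conversion at 5.57 min, making left-handed product at 3.95 × 10⁻⁵ M s⁻¹. Later, at 400 s, the flask holds catalyst intermediate A at 11.6% and catalyst intermediate B at 43.8% of the catalyst, with solid reagent at 25.6% of its charge. Those forms make the drain 0.0576 s⁻¹, so the dissolution share moves from 0.230 to 0.237 and [partner] reckons to 1.56 mM; the flask reads 0.00156 M.

The numbers were set for the occasion; what happens was integrated by code.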